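Rings: A = hydroxylated ring carrying its aryloxy group meta to the bridge, B = para-phenylene, C = 1,2,3-trisubstituted phenol ring, D = meta-phenylene. Everything rests on cutting the CH2–CH2 bridge between rings B and C. Its two benzylic carbons sit para (ring B) and ortho (ring C) to the two ether-bearing carbons. As formyl groups they first activate C–F bonds for both SNAr ether formations and are then joined to each other. The key step, an intramolecular McMurry coupling, closes the 18-membered ring of a linear four-arene dialdehyde (B–O–A–CH2CH2–D–O–C, saturated A/D bridge) in one operation. Hydrogenation and double O-demethylation finish.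

Key step: step 4

Assumption: the target SMILES holds no stereocentre, stereoaxis or alkene, so marchantin C is treated as achiral and no step has to control absolute configuration.

Step 1
Reactants: 1 5-bromo-2-methoxyphenol (ring A); 2 4-fluorobenzaldehyde (ring B)
Product: 3 4-(5-bromo-2-methoxyphenoxy)benzaldehyde
Conditions: K2CO3, DMF, 120 °C
Reagents that add atoms: none
Why: SNAr (addition–elimination): the para-formyl group of 2 stabilises the Meisenheimer adduct of the phenoxide of 1 and fluoride leaves, while the unactivated C–Br bond of ring A stays untouched.

Step 2
Reactants: 4 3-vinylphenol (ring D); 3 4-(5-bromo-2-methoxyphenoxy)benzaldehyde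
Product: 6 4-{5-[2-(3-hydroxyphenyl)ethyl]-2-methoxyphenoxy}benzaldehyde, via bis-9-BBN adduct 5 (not isolated)
Conditions: 4 (1.3 equiv), 9-BBN (1.95 equiv per 4), THF, 0 to 40 °C until gas evolution ends; then 3, Pd(OAc)2/SPhos (cat.), aq K3PO4, THF, 60 °C
Reagents that add atoms: 9-BBN, B1C2CCCC1CCC2 (its boron and carbons stay only in 5; only its hydrogen remains in 6)
Why: Hydroboration followed by B-alkyl Suzuki–Miyaura coupling: 9-BBN places boron on the terminal styrene carbon (the phenol O–H consumes a second equivalent with loss of H2), all B–H is spent before aldehyde 3 enters, and the base-activated primary alkylborane transfers its 2-arylethyl group to the arylpalladium bromide of ring A, giving the saturated A/D bridge without a reduction that would endanger the formyl group.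

Step 3
Reactants: 6 4-{5-[2-(3-hydroxyphenyl)ethyl]-2-methoxyphenoxy}benzaldehyde; 7 2-fluoro-3-methoxybenzaldehyde (ring C)
Product: 8 2-[3-(2-{3-(4-formylphenoxy)-4-methoxyphenyl}ethyl)phenoxy]-3-methoxybenzaldehyde (linear dialdehyde)
Conditions: Cs2CO3, DMF, 90 °C
Reagents that add atoms: none
Why: SNAr: the ortho-formyl group of 7, helped by the inductive pull of the neighbouring methoxy group, activates the C–F bond towards the unhindered ring D phenoxide, and fluoride is a far better leaving group than the aryloxide on ring B, so the existing ether should persist.

Step 4
Reactants: 8 linear dialdehyde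
Product: 9 18-membered cyclic stilbene (E/Z mixture; CH=CH between rings B and C)
Conditions: TiCl4, Zn, pyridine, THF, reflux; 8 added by syringe pump (about 1 mM)
Reagents that add atoms: none
Why: McMurry coupling: low-valent titanium made from TiCl4 and Zn transfers single electrons to both formyl groups, the two ketyl radicals held on titanium couple to a titanium-bound 1,2-diolate, and at reflux this is deoxygenated to the alkene, driven by the strength of the Ti–O bond. The closest known reaction type is the McMurry macrocyclisation of aromatic dialdehydes to cyclic stilbenes, a standard entry to cyclophanes. The one ring closed is the 18-membered ring, by end-to-end C=C formation between the formyl carbon on ring B and the formyl carbon on ring C, with all four benzene rings already in place. No stereocentre is formed, and the E/Z ratio of the new alkene does not matter because step 5 erases it. The selectivity needed is ring closure over intermolecular coupling: slow addition keeps free 8 very dilute, 8 has only two carbonyl groups so no other ring can form, and the saturated A/D bridge plus the two bent C–O–C hinges let the chain fold so that both formyl groups reach the same titanium centre. Diaryl and methyl ethers are inert to the reagent.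

Step 5
Reactants: 9 18-membered cyclic stilbene
Product: 10 marchantin C dimethyl ether
Conditions: H2 (1 atm), 10% Pd/C, EtOAc, rt
Reagents that add atoms: none
Why: Heterogeneous catalytic hydrogenation: the disubstituted stilbene C=C of either geometry takes up H2 on Pd/C while arenes, diaryl ethers and methyl ethers are inert, so both isomers of 9 should converge on 10.

Step 6
Reactants: 10 marchantin C dimethyl ether
Product: 11 marchantin C
Conditions: BBr3, CH2Cl2, −78 °C to rt; then H2O
Reagents that add atoms: none
Why: Lewis acid cleavage of aryl methyl ethers: BBr3 binds the methoxy oxygens and bromide attacks the methyl carbons (SN2), the purely sp2 C–O bonds of the diaryl ethers cannot react this way, and the water quench hydrolyses the aryl borates to the two free phenols.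

Compound list
1 | 5-bromo-2-methoxyphenol | COc1ccc(Br)cc1O | starting material
2 | 4-fluorobenzaldehyde | O=Cc1ccc(F)cc1 | starting material
3 | 4-(5-bromo-2-methoxyphenoxy)benzaldehyde | COc1ccc(Br)cc1Oc1ccc(C=O)cc1 | intermediate
4 | 3-vinylphenol | C=Cc1cccc(O)c1 | starting material
5 | bis-9-BBN adduct: 9-{2-[3-(9-borabicyclo[3.3.1]nonan-9-yloxy)phenyl]ethyl}-9-borabicyclo[3.3.1]nonane (not isolated) | C(Cc1cccc(OB2C3CCCC2CCC3)c1)B1C2CCCC1CCC2 | intermediate
6 | 4-{5-[2-(3-hydroxyphenyl)ethyl]-2-methoxyphenoxy}benzaldehyde | COc1ccc(CCc2cccc(O)c2)cc1Oc1ccc(C=O)cc1 | intermediate
7 | 2-fluoro-3-methoxybenzaldehyde | COc1cccc(C=O)c1F | starting material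
8 | 2-[3-(2-{3-(4-formylphenoxy)-4-methoxyphenyl}ethyl)phenoxy]-3-methoxybenzaldehyde | COc1ccc(CCc2cccc(Oc3c(C=O)cccc3OC)c2)cc1Oc1ccc(C=O)cc1 | intermediate
9 | 18-membered cyclic stilbene, B/C-didehydro derivative of 10 (E/Z mixture, geometry left open because step 5 removes it) | COc1ccc2cc1Oc1ccc(cc1)C=Cc1cccc(OC)c1Oc1cccc(c1)CC2 | intermediate
10 | marchantin C dimethyl ether | COc1ccc2cc1Oc1ccc(cc1)CCc1cccc(OC)c1Oc1cccc(c1)CC2 | intermediate
11 | marchantin C (achiral) | Oc1ccc2cc1Oc1ccc(cc1)CCc1cccc(O)c1Oc1cccc(c1)CC2 | target

Total step count: 6. Longest linear sequence: 6.

Steps most likely to fail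

Step 4: intermolecular carbonyl coupling may outrun ring closure, giving oligomers, or deoxygenation may stall at the diolate stage. The fallback sets out from 8 and comes back at 9. Double Wittig methylenation of 8 (MePPh3Br, KOtBu, THF, 0 °C) should give the bis-styrene F1. Ring-closing metathesis of F1 (Grubbs II catalyst, toluene, 80 °C, high dilution, ethene purged) should then close the same 18-membered stilbene 9.

Step 2: residual boron hydride may reduce the formyl group of 3, and protodeboronation or β-hydride elimination may erode the sp3–sp2 coupling. The fallback sets out from 3 and comes back at 6. Copper-free Sonogashira coupling of 3 with commercial 3-ethynylphenol (PdCl2(MeCN)2/XPhos, Cs2CO3, MeCN, 80 °C) should give the diarylalkyne F2. Hydrogenation of F2 over Pd/C poisoned with diphenyl sulfide (H2, 1 atm, EtOAc, rt) should saturate the alkyne and spare the formyl group, giving 6.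

Step 3: attack at the doubly ortho-flanked C–F carbon may be slow, so that aryloxide exchange at the formyl-activated ether between rings A and B begins to compete. The fallback sets out from 6 and comes back at 8. It is a copper-catalysed Ullmann coupling of 6 with commercial 2-bromo-3-methoxybenzaldehyde (CuI, N,N-dimethylglycine, Cs2CO3, dioxane, 90 °C). Here C–O bond formation runs through an arylcopper intermediate assisted by the ortho-formyl group instead of a Meisenheimer adduct. Compounds new to the list: none F0.

Further compounds
F1 | step 4 | bis-styrene 1-ethenyl-2-[3-(2-{3-(4-ethenylphenoxy)-4-methoxyphenyl}ethyl)phenoxy]-3-methoxybenzene | COc1ccc(CCc2cccc(Oc3c(C=C)cccc3OC)c2)cc1Oc1ccc(C=C)cc1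
F2 | step 2 | diarylalkyne 4-{5-[(3-hydroxyphenyl)ethynyl]-2-methoxyphenoxy}benzaldehyde | COc1ccc(C#Cc2cccc(O)c2)cc1Oc1ccc(C=O)cc1
F0 | step 3 | none | none
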